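## Retrosynthetic overview

1. Target ⇐ hydrolysis of an enol δ-lactone ⇐ lactol ⇐ bicyclic vinylogous acid (free C8–H) + (E)-cinnamaldehyde. The C8–CH(Ph) bond is made last by an intermolecular, amine-catalysed enantioselective Michael addition (benzylic S centre).
2. Bicyclic core ⇐ Dieckmann closure of the carbocycle (C7–C8) from a 5-acyl-6-methyl-dihydropyranone ester; the dihydropyranone ring (O1–C8a) ⇐ cyclodehydration of a hydroxy triketone.
3. Triketone ⇐ C-acetylation of a β-diketone ⇐ intermolecular aldol (then oxidation) of a quaternary methyl-ketone ester with a (2R,3R)-silyloxy aldehyde from methyl (R)-3-hydroxybutanoate.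
4. Quaternary C6 ⇐ Fráter–Seebach prenylation of a (3S)-β-hydroxy ester built from ethyl acetoacetate and a cyclobutylmethyl iodide derived from (−)-verbenone.
5. Ring order: cyclobutane (chiral pool) → dihydropyranone → carbocycle → transient lactol/lactone ring.

Assumption: the commercial (1S,5S)-(−)-verbenone is of high enantiomeric purity.
Assumption: metal salts (enolates, alkoxides, carboxylates) of a numbered compound are counted with that compound; only species of new constitution get their own number.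
Shorthand: CbCH2 = [(1R,3S)-2,2-dimethyl-3-(prop-1-en-2-yl)cyclobutyl]methyl; prenyl = 3-methylbut-2-en-1-yl; TBS = tert-butyldimethylsilyl; core atoms follow chromene numbering (O1, C2, C3, C4, C4a, C5, C6, C7, C8, C8a).

## Route

Step 1
Reactants: 1 (1S,5S)-(−)-verbenone
Product: 3 (1S,3R)-3-acetyl-2,2-dimethylcyclobutane-1-carboxylic acid, via α-keto acid 2 (not isolated)
Conditions: RuCl3·xH2O (2 mol %), NaIO4 (4.2 equiv), CCl4/MeCN/H2O (2:2:3), rt
Reagents that add atoms: sodium periodate, [Na+].[O-]I(=O)(=O)=O; water, O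
Why: RuO4 formed catalytically cleaves the enone C=C and oxidatively decarboxylates the resulting α-keto acid, leaving the two cis ring stereocentres of the chiral-pool bicycle untouched (oxidative alkene cleavage).

Step 2
Reactants: 3 (1S,3R)-3-acetyl-2,2-dimethylcyclobutane-1-carboxylic acid
Product: 4 (1S,3S)-2,2-dimethyl-3-(prop-1-en-2-yl)cyclobutane-1-carboxylic acid
Conditions: Ph3PCH3Br (2.5 equiv), KOtBu (3.6 equiv), THF, 0 °C → rt; dilute HCl work-up
Reagents that add atoms: methyltriphenylphosphonium bromide, C[P+](c1ccccc1)(c1ccccc1)c1ccccc1.[Br-]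
Why: Wittig methylenation of the methyl ketone; the carboxylate is inert and shields the adjacent ring CH from deprotonation, so the cis ring geometry is kept.

Step 3
Reactants: 4 (1S,3S)-2,2-dimethyl-3-(prop-1-en-2-yl)cyclobutane-1-carboxylic acid
Product: 5 [(1S,3S)-2,2-dimethyl-3-(prop-1-en-2-yl)cyclobutyl]methanol
Conditions: LiAlH4 (2 equiv), THF, 0 °C → rt
Reagents that add atoms: none
Why: Hydride reduction of the acid to the primary alcohol does not touch the isolated alkene or the ring stereocentres.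

Step 4
Reactants: 5 [(1S,3S)-2,2-dimethyl-3-(prop-1-en-2-yl)cyclobutyl]methanol
Product: 6 (1S,3S)-1-(iodomethyl)-2,2-dimethyl-3-(prop-1-en-2-yl)cyclobutane
Conditions: I2, PPh3, imidazole, CH2Cl2, 0 °C → rt
Reagents that add atoms: iodine, II
Why: Appel-type iodination is an SN2 displacement at the exocyclic CH2, so no cyclobutylcarbinyl cation and no ring expansion arise.

Step 5
Reactants: 6 (1S,3S)-1-(iodomethyl)-2,2-dimethyl-3-(prop-1-en-2-yl)cyclobutane; 7 ethyl acetoacetate (3 equiv)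
Product: 8 ethyl 2-(CbCH2)-3-oxobutanoate (C2 epimers)
Conditions: NaH (2.8 equiv), DMF, 0 °C; then 6, 70 °C, 24 h
Reagents that add atoms: none
Why: Acetoacetic ester alkylation: the stabilised sodium enolate tolerates the heating needed for SN2 attack on the β-branched primary iodide, and excess 7 suppresses dialkylation.

Step 6
Reactants: 8 ethyl 2-(CbCH2)-3-oxobutanoate
Product: 9 ethyl (3S)-2-(CbCH2)-3-hydroxybutanoate (C2 epimers)
Conditions: H2 (4 atm), RuCl2[(S)-BINAP](dmf)n (1 mol %), EtOH, 50 °C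
Reagents that add atoms: none
Why: Noyori asymmetric hydrogenation reduces the chelating β-keto ester from one face to the 3S carbinol in both C2 epimers, while the unfunctionalised 1,1-disubstituted alkene is not reduced at low pressure; the C2 centre is erased in step 7.

Step 7
Reactants: 9 ethyl (3S)-2-(CbCH2)-3-hydroxybutanoate; 10 prenyl bromide (1.5 equiv)
Product: 11 ethyl (2R)-2-(CbCH2)-2-[(1S)-1-hydroxyethyl]-5-methylhex-4-enoate
Conditions: LiN(i-Pr)2 (2.3 equiv), THF, −78 → −20 °C; then 10, DMPU, −78 → −20 °C; aq. NH4Cl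
Reagents that add atoms: none
Why: Fráter–Seebach alkylation: the chelated lithium alkoxide–enolate is attacked by the allylic bromide anti to the carbinol methyl group, so the 3S carbinol sets the quaternary carbon as 2R (later C6; ester carbon becomes C7, carbinol carbon C5) from either C2 epimer of 9.

Step 8
Reactants: 11 ethyl (2R)-2-(CbCH2)-2-[(1S)-1-hydroxyethyl]-5-methylhex-4-enoate
Product: 12 ethyl (2R)-2-acetyl-2-(CbCH2)-5-methylhex-4-enoate
Conditions: Dess–Martin periodinane, NaHCO3, CH2Cl2, rt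
Reagents that add atoms: none
Why: Dess–Martin oxidation converts the now redundant controlling carbinol into the methyl ketone; the quaternary β-keto ester has no α-hydrogen and cannot epimerise.

Step 9
Reactants: 13 methyl (R)-3-hydroxybutanoate
Product: 14 methyl (2R,3R)-3-hydroxy-2-methylbutanoate
Conditions: LiN(i-Pr)2 (2.2 equiv), THF, −78 → −20 °C; MeI, DMPU, −78 → 0 °C; aq. NH4Cl
Reagents that add atoms: iodomethane, CI
Why: Fráter–Seebach methylation of the chiral-pool dianion gives the anti (2R,3R) product (about 95:5) because the electrophile enters anti to the carbinol methyl group of the lithium chelate.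

Step 10
Reactants: 14 methyl (2R,3R)-3-hydroxy-2-methylbutanoate
Product: 15 methyl (2R,3R)-3-(TBS-oxy)-2-methylbutanoate
Conditions: TBSCl, imidazole, DMF, rt
Reagents that add atoms: tert-butyldimethylsilyl chloride, CC(C)(C)[Si](C)(C)Cl
Why: Silylation protects the secondary alcohol through the enolate, oxidation and acylation steps that follow.

Step 11
Reactants: 15 methyl (2R,3R)-3-(TBS-oxy)-2-methylbutanoate
Product: 16 (2S,3R)-3-(TBS-oxy)-2-methylbutan-1-ol
Conditions: i-Bu2AlH (2.5 equiv), CH2Cl2, −78 → 0 °C; aq. potassium sodium tartrate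
Reagents that add atoms: none
Why: Full hydride reduction to the primary alcohol is more dependable than a partial reduction to the aldehyde (descriptor at C2 changes only by CIP ranking).

Step 12
Reactants: 16 (2S,3R)-3-(TBS-oxy)-2-methylbutan-1-ol
Product: 17 (2R,3R)-3-(TBS-oxy)-2-methylbutanal
Conditions: Dess–Martin periodinane, NaHCO3, CH2Cl2, 0 °C → rt; used crude
Reagents that add atoms: none
Why: Buffered Dess–Martin oxidation gives the α-methyl aldehyde without epimerisation when it is used at once.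

Step 13
Reactants: 12 ethyl (2R)-2-acetyl-2-(CbCH2)-5-methylhex-4-enoate; 17 (2R,3R)-3-(TBS-oxy)-2-methylbutanal
Product: 18 ethyl (2R)-2-(CbCH2)-2-[(4S,5R)-3-hydroxy-4-methyl-5-(TBS-oxy)hexanoyl]-5-methylhex-4-enoate (carbinol epimers)
Conditions: 12, LiN(i-Pr)2 (1.05 equiv), THF, −78 °C; then 17 (1.2 equiv), −78 °C; AcOH quench at −78 °C
Reagents that add atoms: none
Why: Intermolecular aldol addition: 12 can enolise only at its acetyl methyl, and the preformed lithium enolate adds to the aldehyde at −78 °C faster than proton transfer, so the α-centre of 17 survives; the new carbinol is oxidised next.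

Step 14
Reactants: 18 β-hydroxy ketone
Product: 19 ethyl (2R)-2-(CbCH2)-5-methyl-2-[(4R,5R)-4-methyl-3-oxo-5-(TBS-oxy)hexanoyl]hex-4-enoate
Conditions: Dess–Martin periodinane, NaHCO3, CH2Cl2, rt
Reagents that add atoms: none
Why: Dess–Martin oxidation gives the β-diketone under near-neutral conditions that do not epimerise the α-methyl centre.

Step 15
Reactants: 19 β-diketone
Product: 20 ethyl (2R)-2-[(4R,5R)-2-acetyl-4-methyl-3-oxo-5-(TBS-oxy)hexanoyl]-2-(CbCH2)-5-methylhex-4-enoate (enolised triketone)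
Conditions: MgCl2 (1.2 equiv), pyridine (2.5 equiv), AcCl (1.2 equiv), CH2Cl2, 0 °C → rt
Reagents that add atoms: acetyl chloride, CC(=O)Cl
Why: Soft-enolisation C-acylation of the magnesium chelate at the central carbon of the β-diketone gives the 2-acetyl triketone.

Step 16
Reactants: 20 silyl-protected triketone
Product: 22 ethyl (2R)-2-(CbCH2)-5-methyl-2-{[(2R,3R)-2,3,6-trimethyl-4-oxo-3,4-dihydro-2H-pyran-5-yl]carbonyl}hex-4-enoate, via hydroxy triketone 21 (not isolated)
Conditions: HF·pyridine, pyridine/THF, 0 °C → rt; then PPTS (10 mol %), 4 Å MS, CH2Cl2, rt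
Reagents that add atoms: none
Why: Cyclodehydration of a 5-hydroxy-1,3-diketone: the freed hydroxyl adds to the unhindered acetyl carbonyl rather than to the ketone beside the quaternary carbon, and since the carbinol C–O bond is never broken the 2R,3R (trans) centres are retained.

Step 17
Reactants: 22 pyranone ester
Product: 23 (2R,3R,6R)-6-(CbCH2)-5-hydroxy-2,3-dimethyl-6-prenyl-2,3-dihydro-4H-chromene-4,7(6H)-dione
Conditions: LiN(SiMe3)2 (1.5 equiv), THF, −78 → 0 °C; aq. NH4Cl
Reagents that add atoms: none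
Why: Dieckmann condensation: the 6-methyl group, vinylogous to two carbonyls, is the most acidic and most accessible C–H, and its anion closes the six-membered ring on the cis-disposed ester to give the stable vinylogous-acid anion without touching C6.

Step 18
Reactants: 23 bicyclic vinylogous acid; 24 (E)-cinnamaldehyde (1.5 equiv)
Product: 26 lactol (cyclic hemiacetal closed on the C7 enol oxygen; S benzylic centre; anomer mixture), via aldehyde 25 (not isolated)
Conditions: (S)-2-[diphenyl(trimethylsilyloxy)methyl]pyrrolidine (20 mol %), PhCO2H (20 mol %), CH2Cl2, rt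
Reagents that add atoms: none
Why: Iminium-catalysed intermolecular Michael addition: the (S)-diarylprolinol silyl ether shields one face of the (E)-iminium ion of 24, so the only free nucleophilic carbon (C8) adds to the β-carbon from the open face to give the S benzylic centre, and the aldehyde is trapped as the lactol.

Step 19
Reactants: 26 lactol
Product: 27 enol δ-lactone (4-phenyl-3,4-dihydro-2H-pyran-2-one fused at C7(O)–C8)
Conditions: Dess–Martin periodinane, NaHCO3, CH2Cl2, 0 °C → rt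
Reagents that add atoms: none
Why: Dess–Martin oxidation of the lactol to the lactone; 26 has no other oxidisable hydroxyl.

Step 20
Reactants: 27 enol δ-lactone
Product: 28 (3S)-3-[(2R,3R,6R)-6-(CbCH2)-5-hydroxy-2,3-dimethyl-6-prenyl-4,7-dioxo-3,4,6,7-tetrahydro-2H-chromen-8-yl]-3-phenylpropanoic acid (target CNP0103716.3)
Conditions: LiOH (3 equiv), THF/H2O (3:1), 0 °C; then 0.5 M HCl to pH 3–4 at 0 °C
Reagents that add atoms: lithium hydroxide, [Li+].[OH-]; water, O
Why: The enol ester is saponified at 0 °C much faster than anything else reacts, releasing the acid and the enolised triketone; the trans-2,3-dimethyl arrangement is also the thermodynamically preferred one.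

## Compound list

1 | (1S,5S)-(−)-verbenone, (1S,5S)-4,6,6-trimethylbicyclo[3.1.1]hept-3-en-2-one | CC1=CC(=O)[C@H]2C[C@@H]1C2(C)C | starting material
2 | 2-[(1S,3R)-3-acetyl-2,2-dimethylcyclobutyl]-2-oxoacetic acid | CC(=O)[C@@H]1C[C@H](C(=O)C(=O)O)C1(C)C | intermediate (not isolated)
3 | (1S,3R)-3-acetyl-2,2-dimethylcyclobutane-1-carboxylic acid | CC(=O)[C@@H]1C[C@H](C(=O)O)C1(C)C | intermediate
4 | (1S,3S)-2,2-dimethyl-3-(prop-1-en-2-yl)cyclobutane-1-carboxylic acid | C=C(C)[C@@H]1C[C@H](C(=O)O)C1(C)C | intermediate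
5 | [(1S,3S)-2,2-dimethyl-3-(prop-1-en-2-yl)cyclobutyl]methanol | C=C(C)[C@@H]1C[C@H](CO)C1(C)C | intermediate
6 | (1S,3S)-1-(iodomethyl)-2,2-dimethyl-3-(prop-1-en-2-yl)cyclobutane | C=C(C)[C@@H]1C[C@H](CI)C1(C)C | intermediate
7 | ethyl acetoacetate (ethyl 3-oxobutanoate) | CCOC(=O)CC(C)=O | starting material
8 | ethyl 2-{[(1R,3S)-2,2-dimethyl-3-(prop-1-en-2-yl)cyclobutyl]methyl}-3-oxobutanoate (C2 epimers) | CCOC(=O)C(C[C@H]1C[C@@H](C(C)=C)C1(C)C)C(C)=O | intermediate
9 | ethyl (3S)-2-{[(1R,3S)-2,2-dimethyl-3-(prop-1-en-2-yl)cyclobutyl]methyl}-3-hydroxybutanoate (C2 epimers) | CCOC(=O)C(C[C@H]1C[C@@H](C(C)=C)C1(C)C)[C@H](C)O | intermediate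
10 | prenyl bromide (1-bromo-3-methylbut-2-ene) | CC(C)=CCBr | starting material
11 | ethyl (2R)-2-{[(1R,3S)-2,2-dimethyl-3-(prop-1-en-2-yl)cyclobutyl]methyl}-2-[(1S)-1-hydroxyethyl]-5-methylhex-4-enoate | C[C@H](O)[C@](C[C@H]1C[C@@H](C(C)=C)C1(C)C)(CC=C(C)C)C(=O)OCC | intermediate
12 | ethyl (2R)-2-acetyl-2-{[(1R,3S)-2,2-dimethyl-3-(prop-1-en-2-yl)cyclobutyl]methyl}-5-methylhex-4-enoate | CC(=O)[C@](C[C@H]1C[C@@H](C(C)=C)C1(C)C)(CC=C(C)C)C(=O)OCC | intermediate
13 | methyl (R)-3-hydroxybutanoate | C[C@@H](O)CC(=O)OC | starting material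
14 | methyl (2R,3R)-3-hydroxy-2-methylbutanoate | C[C@@H](O)[C@@H](C)C(=O)OC | intermediate
15 | methyl (2R,3R)-3-[(tert-butyldimethylsilyl)oxy]-2-methylbutanoate | C[C@@H](O[Si](C)(C)C(C)(C)C)[C@@H](C)C(=O)OC | intermediate
16 | (2S,3R)-3-[(tert-butyldimethylsilyl)oxy]-2-methylbutan-1-ol | C[C@@H](O[Si](C)(C)C(C)(C)C)[C@@H](C)CO | intermediate
17 | (2R,3R)-3-[(tert-butyldimethylsilyl)oxy]-2-methylbutanal | C[C@@H](O[Si](C)(C)C(C)(C)C)[C@@H](C)C=O | intermediate
18 | ethyl (2R)-2-{[(1R,3S)-2,2-dimethyl-3-(prop-1-en-2-yl)cyclobutyl]methyl}-2-[(4S,5R)-5-[(tert-butyldimethylsilyl)oxy]-3-hydroxy-4-methylhexanoyl]-5-methylhex-4-enoate (carbinol epimers) | C[C@@H](O[Si](C)(C)C(C)(C)C)[C@@H](C)C(O)CC(=O)[C@](C[C@H]1C[C@@H](C(C)=C)C1(C)C)(CC=C(C)C)C(=O)OCC | intermediate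
19 | ethyl (2R)-2-{[(1R,3S)-2,2-dimethyl-3-(prop-1-en-2-yl)cyclobutyl]methyl}-2-[(4R,5R)-5-[(tert-butyldimethylsilyl)oxy]-4-methyl-3-oxohexanoyl]-5-methylhex-4-enoate | C[C@@H](O[Si](C)(C)C(C)(C)C)[C@@H](C)C(=O)CC(=O)[C@](C[C@H]1C[C@@H](C(C)=C)C1(C)C)(CC=C(C)C)C(=O)OCC | intermediate
20 | ethyl (2R)-2-[(4R,5R)-2-acetyl-5-[(tert-butyldimethylsilyl)oxy]-4-methyl-3-oxohexanoyl]-2-{[(1R,3S)-2,2-dimethyl-3-(prop-1-en-2-yl)cyclobutyl]methyl}-5-methylhex-4-enoate (enolised triketone, drawn as keto form) | C[C@@H](O[Si](C)(C)C(C)(C)C)[C@@H](C)C(=O)C(C(C)=O)C(=O)[C@](C[C@H]1C[C@@H](C(C)=C)C1(C)C)(CC=C(C)C)C(=O)OCC | intermediate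
21 | ethyl (2R)-2-[(4R,5R)-2-acetyl-5-hydroxy-4-methyl-3-oxohexanoyl]-2-{[(1R,3S)-2,2-dimethyl-3-(prop-1-en-2-yl)cyclobutyl]methyl}-5-methylhex-4-enoate | C[C@@H](O)[C@@H](C)C(=O)C(C(C)=O)C(=O)[C@](C[C@H]1C[C@@H](C(C)=C)C1(C)C)(CC=C(C)C)C(=O)OCC | intermediate (not isolated)
22 | ethyl (2R)-2-{[(1R,3S)-2,2-dimethyl-3-(prop-1-en-2-yl)cyclobutyl]methyl}-5-methyl-2-{[(2R,3R)-2,3,6-trimethyl-4-oxo-3,4-dihydro-2H-pyran-5-yl]carbonyl}hex-4-enoate | C[C@H]1OC(C)=C(C(=O)[C@](C[C@H]2C[C@@H](C(C)=C)C2(C)C)(CC=C(C)C)C(=O)OCC)C(=O)[C@@H]1C | intermediate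
23 | (2R,3R,6R)-6-{[(1R,3S)-2,2-dimethyl-3-(prop-1-en-2-yl)cyclobutyl]methyl}-5-hydroxy-2,3-dimethyl-6-(3-methylbut-2-en-1-yl)-2,3-dihydro-4H-chromene-4,7(6H)-dione | C=C(C)[C@@H]1C[C@H](C[C@@]2(CC=C(C)C)C(=O)C=C3O[C@H](C)[C@@H](C)C(=O)C3=C2O)C1(C)C | intermediate
24 | (E)-cinnamaldehyde | O=C/C=C/c1ccccc1 | starting material
25 | (3S)-3-[(2R,3R,6R)-6-{[(1R,3S)-2,2-dimethyl-3-(prop-1-en-2-yl)cyclobutyl]methyl}-5-hydroxy-2,3-dimethyl-6-(3-methylbut-2-en-1-yl)-4,7-dioxo-3,4,6,7-tetrahydro-2H-chromen-8-yl]-3-phenylpropanal | C=C(C)[C@@H]1C[C@H](C[C@@]2(CC=C(C)C)C(=O)C([C@@H](CC=O)c3ccccc3)=C3O[C@H](C)[C@@H](C)C(=O)C3=C2O)C1(C)C | intermediate (not isolated)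
26 | lactol of 25: 2-hydroxy-4-phenyl-3,4-dihydro-2H-pyran ring fused across C7(O)–C8, C5 as ketone, C4a=C8a and C7=C8 double bonds; all centres as in 25 (C6 is formally S here only because the CIP ranking of C5 and C7 is exchanged); anomer mixture | C=C(C)[C@@H]1C[C@H](C[C@]2(CC=C(C)C)C(=O)C3=C(O[C@H](C)[C@@H](C)C3=O)C4=C2OC(O)C[C@H]4c5ccccc5)C1(C)C | intermediate
27 | enol δ-lactone: as 26 with the lactol carbon oxidised to C=O (4-phenyl-3,4-dihydro-2H-pyran-2-one fused across C7(O)–C8) | C=C(C)[C@@H]1C[C@H](C[C@]2(CC=C(C)C)C(=O)C3=C(O[C@H](C)[C@@H](C)C3=O)C4=C2OC(=O)C[C@H]4c5ccccc5)C1(C)C | intermediate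
28 | (3S)-3-[(2R,3R,6R)-6-{[(1R,3S)-2,2-dimethyl-3-(prop-1-en-2-yl)cyclobutyl]methyl}-5-hydroxy-2,3-dimethyl-6-(3-methylbut-2-en-1-yl)-4,7-dioxo-3,4,6,7-tetrahydro-2H-chromen-8-yl]-3-phenylpropanoic acid | C=C(C)[C@@H]1C[C@H](C[C@@]2(CC=C(C)C)C(=O)C([C@@H](CC(=O)O)c3ccccc3)=C3O[C@H](C)[C@@H](C)C(=O)C3=C2O)C1(C)C | target

## Totals and risk

Total step count: 20. Longest linear sequence: 16 steps (steps 1–8, then 13–20); the aldehyde branch (steps 9–12) is 4 steps.

The three steps most likely to fail: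

**Step 6 (asymmetric hydrogenation).** The isopropenyl group may be partly reduced or isomerised, and the 3S selectivity on this bulky α-substituted keto ester is untested. Fallback (chiral-pool carbinol instead of hydrogenation): it sets out from alcohol 5 and comes back at 9, so steps 5 and 6 are not needed. Alcohol 5 is converted with Tf2O and 2,6-lutidine (CH2Cl2, −78 °C) into [(1S,3S)-2,2-dimethyl-3-(prop-1-en-2-yl)cyclobutyl]methyl trifluoromethanesulfonate F1. Commercial ethyl (S)-3-hydroxybutanoate F2 is turned into its dilithium alkoxide–enolate (LiN(i-Pr)2, 2.2 equiv, THF, −78 → −20 °C) and alkylated with F1 (THF/DMPU, −78 → −40 °C). This Fráter–Seebach alkylation gives 9 as its single (2S,3S) diastereomer, which enters step 7 unchanged.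

**Step 17 (Dieckmann closure).** The ester is α-quaternary and hindered, and any deprotonation at C3 of the pyranone would open the ring by E1cB and scramble C2/C3. Fallback (carbocycle before pyranone): it sets out from triketone 20 and comes back at 23. Treating 20 with LiN(i-Pr)2 (3.3 equiv, THF, −78 → 0 °C) forms the dianion at the central carbon and the acetyl methyl, which closes on the ester. The product is the monocyclic acyl trione (drawn tautomer) 2-[(2R,3R)-3-(TBS-oxy)-2-methylbutanoyl]-3,5-dihydroxy-6-(CbCH2)-6-prenylcyclohexa-2,4-dien-1-one F3. HF·pyridine then frees the alcohol to give the hydroxy acyl trione F4 (not isolated). With PPTS and 4 Å MS, F4 closes by intramolecular vinylogous ester formation on the enol carbon next to the unsubstituted ring CH (the other enol carbon is flanked by the quaternary centre), giving 23 with retention at C2.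

**Step 18 (organocatalytic Michael addition).** The nucleophile is acidic and hindered, so conversion or selectivity may be low on this late intermediate. Fallback (acid-level acceptor, no oxidation step): it sets out from 23 and comes back at 27, so step 19 is not needed. 23 is added to 5-benzylidene-2,2-dimethyl-1,3-dioxane-4,6-dione F5 (Knoevenagel product of benzaldehyde and Meldrum's acid) with a cinchona-derived bifunctional squaramide catalyst (10 mol %, CH2Cl2, −20 °C). The quinine or quinidine series is chosen in a test run so that the S centre results. The Michael adduct, 5-[(S)-(core-8-yl)(phenyl)methyl]-2,2-dimethyl-1,3-dioxane-4,6-dione F6, is not isolated. On warming (toluene, 60 °C) the C7 enol oxygen opens the dioxanedione, acetone and CO2 are lost, and lactone 27 results, which goes on to step 20.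

## Further compounds

F1 | step 6 | [(1S,3S)-2,2-dimethyl-3-(prop-1-en-2-yl)cyclobutyl]methyl trifluoromethanesulfonate | C=C(C)[C@@H]1C[C@H](COS(=O)(=O)C(F)(F)F)C1(C)C
F2 | step 6 | ethyl (S)-3-hydroxybutanoate | CCOC(=O)C[C@H](C)O
F3 | step 17 | 2-[(2R,3R)-3-[(tert-butyldimethylsilyl)oxy]-2-methylbutanoyl]-3,5-dihydroxy-6-{[(1R,3S)-2,2-dimethyl-3-(prop-1-en-2-yl)cyclobutyl]methyl}-6-(3-methylbut-2-en-1-yl)cyclohexa-2,4-dien-1-one (drawn tautomer; quaternary centre as in 23) | C[C@@H](O[Si](C)(C)C(C)(C)C)[C@@H](C)C(=O)C1=C(O)C=C(O)[C@@](C[C@H]2C[C@@H](C(C)=C)C2(C)C)(CC=C(C)C)C1=O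
F4 | step 17 | 2-[(2R,3R)-3-hydroxy-2-methylbutanoyl]-3,5-dihydroxy-6-{[(1R,3S)-2,2-dimethyl-3-(prop-1-en-2-yl)cyclobutyl]methyl}-6-(3-methylbut-2-en-1-yl)cyclohexa-2,4-dien-1-one (drawn tautomer) | C[C@@H](O)[C@@H](C)C(=O)C1=C(O)C=C(O)[C@@](C[C@H]2C[C@@H](C(C)=C)C2(C)C)(CC=C(C)C)C1=O
F5 | step 18 | 5-benzylidene-2,2-dimethyl-1,3-dioxane-4,6-dione | CC1(C)OC(=O)C(=Cc2ccccc2)C(=O)O1
F6 | step 18 | 5-{(S)-[(2R,3R,6R)-6-{[(1R,3S)-2,2-dimethyl-3-(prop-1-en-2-yl)cyclobutyl]methyl}-5-hydroxy-2,3-dimethyl-6-(3-methylbut-2-en-1-yl)-4,7-dioxo-3,4,6,7-tetrahydro-2H-chromen-8-yl](phenyl)methyl}-2,2-dimethyl-1,3-dioxane-4,6-dione | C=C(C)[C@@H]1C[C@H](C[C@@]2(CC=C(C)C)C(=O)C([C@@H](C4C(=O)OC(C)(C)OC4=O)c4ccccc4)=C3O[C@H](C)[C@@H](C)C(=O)C3=C2O)C1(C)C
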